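**Plan**

- The retrosynthesis first closes the acid and the C5 hydroxyl to a γ-lactone and masks the C3/C4 diol and the catechol. It then cuts two bonds at C1 in one operation: C1–C7 (ring carbon to carboxyl carbon) and the acyl C–O bond of the caffeate, the C1 oxygen being a former ketone oxygen.
- The feature that allows this: C1 of the cyclohexane ring is a quaternary carbon holding both the carboxyl carbon and the acyloxy oxygen. This is an α-acyloxy acid, the pattern a Passerini reaction lays down on a ketone carbon.
- Forward, the carbocycle comes intact from (−)-quinic acid. C1 is trimmed to a ketone (acetonide/lactone, lactone reduction, glycol cleavage, C5 silylation), then joined in one step with di-O-acetylcaffeic acid and 2-bromo-6-isocyanopyridine.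
- The only ring closed afterwards is a temporary γ-lactone (C5–O onto C7, expelling the aminopyridine). Aqueous acid then opens it and removes the acetonide and acetates.
- C3, C4 and C5 are carried from quinic acid and the E-alkene from caffeic acid. C1 is set in the three-component step by attack anti to the acetonide, and the lactonisation, possible only for the C1 epimer with C7 cis to C5–O, removes the wrong epimer.

Key step: step 8

Remark on numbering: quinic acid numbering is kept for all cyclohexane compounds, ketones included (C1 = carbon that carries or will carry the carboxyl carbon C7; C3/C4 = cis-diol; C5 = oxygen cis to C7).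
Assumption: 2-bromo-6-isocyanopyridine is prepared fresh, since electron-poor aryl isocyanides have limited shelf life.

**Step 1**
Reactants: 1 (−)-quinic acid
Product: 2 3,4-O-isopropylidene-1,5-quinide
Conditions: 2,2-dimethoxypropane, TsOH·H2O (cat.), acetone, reflux
Reagents that add atoms: 2,2-dimethoxypropane, COC(C)(C)OC
Why: Acid-catalysed transketalisation picks out the only cis-vicinal diol (C3/C4), and under the same conditions the C5 hydroxyl, cis to the carboxyl, closes the γ-lactone (acetonide formation with lactonisation), no stereocentre being touched.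

**Step 2**
Reactants: 2 3,4-O-isopropylidene-1,5-quinide
Product: 3 1-C-(hydroxymethyl)-3,4-O-isopropylidenecyclohexane-1,3,4,5-tetrol (C1–OH, C5–OH and CH2OH free)
Conditions: NaBH4, EtOH, 0 °C to rt
Reagents that add atoms: none
Why: Hydride reduction of the strained bicyclic γ-lactone to the primary alcohol frees the C5 hydroxyl and creates the 1,2-diol at C1/C7, while the acetonide is inert to borohydride.

**Step 3**
Reactants: 3 1-C-(hydroxymethyl)-3,4-O-isopropylidenecyclohexane-1,3,4,5-tetrol
Product: 4 (3R,4S,5R)-5-hydroxy-3,4-O-isopropylidenedioxycyclohexanone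
Conditions: NaIO4, aqueous phosphate buffer (pH 7), 0 °C to rt
Reagents that add atoms: none
Why: Malaprade glycol cleavage through the cyclic periodate ester of the only free vicinal diol (C1–OH/CH2OH) excises C7 as formaldehyde and leaves the C1 ketone; the isolated C5 hydroxyl and the ketal-protected diol cannot react.

**Step 4**
Reactants: 4 (3R,4S,5R)-5-hydroxy-3,4-O-isopropylidenedioxycyclohexanone
Product: 5 5-O-(tert-butyldimethylsilyl)-3,4-O-isopropylidene-3,4,5-trihydroxycyclohexanone
Conditions: TBSCl, imidazole, DMF, 0 °C to rt
Reagents that add atoms: tert-butyldimethylsilyl chloride, CC(C)(C)[Si](C)(C)Cl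
Why: Imidazole-mediated silylation of the secondary alcohol is mild enough that the β-oxygenated ketone should not eliminate to the enone, and the silyl ether later keeps the C5 oxygen from intercepting the nitrilium carbon.

**Step 5**
Reactants: 6 caffeic acid
Product: 7 (E)-3,4-diacetoxycinnamic acid
Conditions: Ac2O, pyridine, DMAP (cat.), rt; aqueous HCl work-up
Reagents that add atoms: acetic anhydride, CC(=O)OC(C)=O
Why: DMAP-catalysed O-acetylation masks both phenols, which would otherwise oxidise or compete as acid components, and the carboxylic acid is recovered free after the acidic aqueous quench.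

**Step 6**
Reactants: 8 2-amino-6-bromopyridine
Product: 9 N-(6-bromopyridin-2-yl)formamide
Conditions: HCOOH/Ac2O (premixed, 55 °C), then 8, THF, 0 °C to rt
Reagents that add atoms: formic acid, O=CO (transferred as acetic formic anhydride, CC(=O)OC=O, made in the flask)
Why: N-formylation of the weakly nucleophilic aminopyridine by the mixed anhydride, which delivers the formyl group because its formyl carbonyl is the more electrophilic and less hindered one.

**Step 7**
Reactants: 9 N-(6-bromopyridin-2-yl)formamide
Product: 10 2-bromo-6-isocyanopyridine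
Conditions: POCl3, Et3N, CH2Cl2, −10 to 0 °C; aqueous Na2CO3 work-up
Reagents that add atoms: none
Why: Formamide dehydration (O-phosphorylation, then base-induced elimination) is the standard isocyanide synthesis, and the basic work-up protects the acid-sensitive isocyanide.

**Step 8**
Reactants: 5 5-O-(tert-butyldimethylsilyl)-3,4-O-isopropylidene-3,4,5-trihydroxycyclohexanone; 7 (E)-3,4-diacetoxycinnamic acid; 10 2-bromo-6-isocyanopyridine
Product: 12 N-(6-bromopyridin-2-yl) amide of 1-O-(3,4-di-O-acetylcaffeoyl)-5-O-(tert-butyldimethylsilyl)-3,4-O-isopropylidenequinic acid, via α-hydroxy O-acyl imidate 11 (not isolated)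
Conditions: 7 (1.2 equiv), 10 (1.3 equiv), CH2Cl2 (1 M in 5), rt, 48–72 h
Reagents that add atoms: none
Why: In a concentrated aprotic medium acid 7 hydrogen-bonds the C1 carbonyl of 5, the isocyanide carbon of 10 adds to C1 while the carboxylate oxygen adds to the same isocyanide carbon (α-addition) to give imidate 11, and an O-to-O acyl shift through a five-membered cyclic transition state (Mumm-type rearrangement) moves the diacetylcaffeoyl group onto the C1 oxygen and leaves the secondary amide. The closest known reaction type is the Passerini reaction of cyclohexanones with cinnamic acids and convertible aryl isocyanides, and here the ketone is inductively activated by the β-oxygens at C3 and C5. No ring is closed; the C1–C7 bond and the C1–O–acyl linkage are formed, so the hindered tertiary ester arises by intramolecular transfer and not by acylating a tertiary alcohol. The one new stereocentre, C1, is controlled by the ring: in the chair with C4–O and C5–OSi equatorial, the axial C3–O bond of the cis-fused dioxolane and its endo methyl shield the face of axial approach, so the isocyanide should enter equatorially, anti to the acetonide and cis to C5–OSi, placing the acyloxy group axial and cis to C3–O as in quinic acid. The step needs this facial selectivity and ketone addition in preference to isocyanide oligomerisation; the substrate provides the first through the acetonide, and the second is served by high concentration, a slight excess of 7 and 10, and the silyl ether that prevents the C5 oxygen from trapping the nitrilium carbon.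

**Step 9**
Reactants: 12 N-(6-bromopyridin-2-yl) amide of 1-O-(3,4-di-O-acetylcaffeoyl)-5-O-(tert-butyldimethylsilyl)-3,4-O-isopropylidenequinic acid
Product: 14 1-O-(3,4-di-O-acetylcaffeoyl)-3,4-O-isopropylidene-1,5-quinide, via C5-hydroxy amide 13 (not isolated)
Conditions: HF·pyridine, pyridine, THF, 0 °C to rt; then CSA (1.2 equiv), toluene, 70 °C
Reagents that add atoms: none
Why: Fluoride cleaves the Si–O bond without harming acetonide, acetates or the cinnamate, and acid then drives an intramolecular acyl substitution (γ-hydroxy amide to γ-lactone, 5-exo-trig) in which the weakly basic 2-amino-6-bromopyridine is the leaving group; only the C1 epimer with C7 cis to C5–O can cyclise, so the minor epimer stays behind as an open amide and is separated.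

**Step 10**
Reactants: 14 1-O-(3,4-di-O-acetylcaffeoyl)-3,4-O-isopropylidene-1,5-quinide
Product: 15 1-O-caffeoylquinic acid
Conditions: 2 M HCl (aq)/THF (3:1), rt, several days
Reagents that add atoms: water, O
Why: Aqueous acid hydrolyses the ketal, the two phenolic acetates and the strained γ-lactone, while the hindered tertiary cinnamate reacts far more slowly, and acidic conditions avoid the base-induced acyl migration typical of caffeoylquinic acids; no stereocentre is affected.

**Compound list**

1 | (−)-quinic acid, (1S,3R,4S,5R)-1,3,4,5-tetrahydroxycyclohexane-1-carboxylic acid | O[C@]1(C(=O)O)C[C@@H](O)[C@H](O)[C@H](O)C1 | starting material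
2 | 3,4-O-isopropylidene-1,5-quinide (γ-lactone between C7 and O5, acetonide on O3/O4, C1–OH free) | O[C@]1(C(=O)O2)C[C@@H]2[C@H](O3)[C@H](OC3(C)C)C1 | intermediate
3 | 1-C-(hydroxymethyl)-3,4-O-isopropylidenecyclohexane-1,3,4,5-tetrol (configuration of quinic acid at C1, C3, C4, C5) | O[C@]1(CO)C[C@@H](O)[C@H](O2)[C@H](OC2(C)C)C1 | intermediate
4 | (3R,4S,5R)-5-hydroxy-3,4-O-isopropylidenedioxycyclohexanone (C5–OH trans to the acetonide) | O=C1C[C@@H](O)[C@H](O2)[C@H](OC2(C)C)C1 | intermediate
5 | 5-O-(tert-butyldimethylsilyl)-3,4-O-isopropylidene-3,4,5-trihydroxycyclohexanone (silyl ether of 4, configuration unchanged) | O=C1C[C@@H](O[Si](C)(C)C(C)(C)C)[C@H](O2)[C@H](OC2(C)C)C1 | intermediate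
6 | caffeic acid, (E)-3,4-dihydroxycinnamic acid | O=C(O)/C=C/c1ccc(O)c(O)c1 | starting material
7 | (E)-3,4-diacetoxycinnamic acid (di-O-acetylcaffeic acid) | CC(=O)Oc1ccc(/C=C/C(=O)O)cc1OC(C)=O | intermediate
8 | 2-amino-6-bromopyridine | Nc1cccc(Br)n1 | starting material
9 | N-(6-bromopyridin-2-yl)formamide | O=CNc1cccc(Br)n1 | intermediate
10 | 2-bromo-6-isocyanopyridine | [C-]#[N+]c1cccc(Br)n1 | intermediate
11 | α-hydroxy O-acyl imidate (not isolated, step 8): C1 bears a free OH and the carbon C7, which is doubly bonded to the N of the 6-bromopyridin-2-yl group and singly bonded to the O of the diacetylcaffeoyl group; C1 configuration as in 12 | O[C@]1(C(=Nc2cccc(Br)n2)OC(=O)/C=C/c2ccc(OC(C)=O)c(OC(C)=O)c2)C[C@@H](O[Si](C)(C)C(C)(C)C)[C@H](O3)[C@H](OC3(C)C)C1 | intermediate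
12 | N-(6-bromopyridin-2-yl) amide of 1-O-(3,4-di-O-acetylcaffeoyl)-5-O-(tert-butyldimethylsilyl)-3,4-O-isopropylidenequinic acid (C1 acyloxy cis to the acetonide, carboxamide cis to C5–OSi) | O=C(/C=C/c1ccc(OC(C)=O)c(OC(C)=O)c1)O[C@]1(C(=O)Nc2cccc(Br)n2)C[C@@H](O[Si](C)(C)C(C)(C)C)[C@H](O3)[C@H](OC3(C)C)C1 | intermediate
13 | C5-hydroxy amide (not isolated, step 9): 12 without the silyl group | O=C(/C=C/c1ccc(OC(C)=O)c(OC(C)=O)c1)O[C@]1(C(=O)Nc2cccc(Br)n2)C[C@@H](O)[C@H](O3)[C@H](OC3(C)C)C1 | intermediate
14 | 1-O-(3,4-di-O-acetylcaffeoyl)-3,4-O-isopropylidene-1,5-quinide | O=C(/C=C/c1ccc(OC(C)=O)c(OC(C)=O)c1)O[C@]1(C(=O)O2)C[C@@H]2[C@H](O3)[C@H](OC3(C)C)C1 | intermediate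
15 | 1-O-caffeoylquinic acid | O=C(/C=C/c1ccc(O)c(O)c1)O[C@]1(C(=O)O)C[C@@H](O)[C@H](O)[C@H](O)C1 | target

**Step count**

Total: 10 steps. Longest linear sequence: 7 steps (1, 2, 3, 4, 8, 9, 10); steps 5 and 6–7 are side branches that supply 7 and 10.

**Steps most likely to fail**

1. Step 8. The α-addition of the electron-poor aryl isocyanide to the ketone may be slow enough for oligomerisation of 10 to take over, or the facial selectivity at C1 may be poor. The fallback sets out from 2 and 7 and returns at 14. Acid 7 is converted with oxalyl chloride and catalytic DMF in CH2Cl2 into (E)-3,4-diacetoxycinnamoyl chloride F1. The free tertiary C1 hydroxyl of lactone 2 is then acylated with it (DMAP, pyridine, CH2Cl2, rt to 40 °C) to give 14 directly. C1 keeps the configuration of quinic acid, so the stereochemical question disappears, at the price of an intermolecular acylation of a tertiary alcohol.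

2. Step 9. Displacement of the aminopyridine by the C5 hydroxyl may stall under acid, or the acetonide may be lost on prolonged exposure. The fallback sets out from 12 and returns at 14. The amide nitrogen of 12 is acylated with Boc2O and DMAP in MeCN to give the N-Boc imide F2. HF·pyridine then removes the silyl group to give the C5-hydroxy N-Boc imide F3. Its doubly acylated nitrogen is displaced by the C5 hydroxyl on addition of Et3N, giving 14 and the Boc-protected aminopyridine.

3. Step 4. β-Elimination of the C5 oxygen to the enone may compete under the basic silylation conditions. The fallback sets out from 2 and returns at 5. Lactone 2 is opened with catalytic NaOMe in MeOH to methyl 3,4-O-isopropylidenequinate F4. Its secondary C5 hydroxyl is silylated (TBSCl, imidazole, DMF) to give methyl 5-O-(tert-butyldimethylsilyl)-3,4-O-isopropylidenequinate F5. The ester is reduced with LiBH4 in THF to the 5-O-silylated C1 diol F6, and NaIO4 cleavage of the diol gives 5, so the hydroxyl is already protected when the ketone appears.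

**Further compounds**

F1 | step 8 | (E)-3,4-diacetoxycinnamoyl chloride | CC(=O)Oc1ccc(/C=C/C(Cl)=O)cc1OC(C)=O
F2 | step 9 | N-Boc-N-(6-bromopyridin-2-yl) imide of 1-O-(3,4-di-O-acetylcaffeoyl)-5-O-(tert-butyldimethylsilyl)-3,4-O-isopropylidenequinic acid | O=C(/C=C/c1ccc(OC(C)=O)c(OC(C)=O)c1)O[C@]1(C(=O)N(C(=O)OC(C)(C)C)c2cccc(Br)n2)C[C@@H](O[Si](C)(C)C(C)(C)C)[C@H](O3)[C@H](OC3(C)C)C1
F3 | step 9 | C5-hydroxy N-Boc-N-(6-bromopyridin-2-yl) imide (F2 without the silyl group) | O=C(/C=C/c1ccc(OC(C)=O)c(OC(C)=O)c1)O[C@]1(C(=O)N(C(=O)OC(C)(C)C)c2cccc(Br)n2)C[C@@H](O)[C@H](O3)[C@H](OC3(C)C)C1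
F4 | step 4 | methyl 3,4-O-isopropylidenequinate | O[C@]1(C(=O)OC)C[C@@H](O)[C@H](O2)[C@H](OC2(C)C)C1
F5 | step 4 | methyl 5-O-(tert-butyldimethylsilyl)-3,4-O-isopropylidenequinate | O[C@]1(C(=O)OC)C[C@@H](O[Si](C)(C)C(C)(C)C)[C@H](O2)[C@H](OC2(C)C)C1
F6 | step 4 | 5-O-(tert-butyldimethylsilyl)-1-C-(hydroxymethyl)-3,4-O-isopropylidenecyclohexane-1,3,4,5-tetrol | O[C@]1(CO)C[C@@H](O[Si](C)(C)C(C)(C)C)[C@H](O2)[C@H](OC2(C)C)C1
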